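The six-membered ring is closed by joining C4, the carbinol carbon, to C5, the epoxide CH carbon, while C5=C6 is still an alkene: an intramolecular Nozaki–Hiyama–Kishi addition of a (Z)-alkenyl iodide to a lactol-masked (Z)-enal. The step exploits the syn relation between the C4 hydroxyl and the C5–C6 oxirane next to the C1 ketone of the cyclohexenone ring. It should deliver a cis-cyclohexa-2,5-diene-1,4-diol in which a CBS-set C1 carbinol fixes C4 through a chromium chelate; both hydroxyls then direct the epoxidation before C1 is oxidised. The precursor is a 2,5-dihydrofuran-2-ol bearing a 1-iodopenta-1,4-dien-2-yl arm; both side chains are finished late.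

Key step: step 8

Remark: ring atoms are numbered C1 (ketone carbon), C2 (heptenyl-bearing carbon), C3 (hydroxymethyl-bearing carbon), C4 (carbinol carbon), C5 (epoxide CH) and C6 (quaternary epoxide carbon); TBS = tert-butyl(dimethyl)silyl, TES = triethylsilyl, TMS = trimethylsilyl.
Remark: compounds 1, 2, 5, 10, 19 and 21 are taken as commercially available.

Step 1
Reactants: 1 3,4-dibromofuran-2(5H)-one; 2 (tributylstannyl)methanol
Product: 3 3-bromo-4-(hydroxymethyl)furan-2(5H)-one
Conditions: Pd(PPh3)4 (5 mol %), 1,4-dioxane, 90 °C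
Reagents that add atoms: none
Why: Stille cross-coupling: zerovalent palladium should insert only into the C4–Br bond of the butenolide, which is a vinylogous acyl bromide, so the hydroxymethyl group enters at the β-carbon and the α-bromine (the later C2–Br) is kept.

Step 2
Reactants: 3 3-bromo-4-(hydroxymethyl)furan-2(5H)-one
Product: 4 3-bromo-4-[(TBS-oxy)methyl]furan-2(5H)-one
Conditions: TBSCl, imidazole, CH2Cl2, 0 °C to rt
Reagents that add atoms: tert-butyl(chloro)dimethylsilane, CC(C)(C)[Si](C)(C)Cl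
Why: Standard silyl ether formation on the only hydroxyl group protects the future C3 hydroxymethyl arm for the organometallic and oxidation steps that follow.

Step 3
Reactants: 4 3-bromo-4-[(TBS-oxy)methyl]furan-2(5H)-one; 5 ethynyltrimethylsilane
Product: 7 (4Z)-4-bromo-5-[(TBS-oxy)methyl]-1-(trimethylsilyl)-6-(TMS-oxy)hex-4-en-1-yn-3-one, via cerium alkoxide 6 (not isolated)
Conditions: 5, n-BuLi, THF, −78 °C; anhydrous CeCl3, −78 °C; add 4; then Me3SiCl, −78 to 0 °C
Reagents that add atoms: chlorotrimethylsilane, C[Si](C)(C)Cl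
Why: Acylation of an acetylide by a lactone (1,2-addition of the weakly basic organocerium reagent to the lactone carbonyl, ring opening of the adduct and O-silylation of the released primary alkoxide) should give the open ynone, the Z geometry of the tetrasubstituted C2=C3 alkene being inherited from the ring.

Step 4
Reactants: 7 (4Z)-4-bromo-5-[(TBS-oxy)methyl]-1-(trimethylsilyl)-6-(TMS-oxy)hex-4-en-1-yn-3-one
Product: 9 (2Z,4S)-3-bromo-2-[(TBS-oxy)methyl]hex-2-en-5-yne-1,4-diol, via silylated propargylic alcohol 8 (not isolated)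
Conditions: (R)-2-methyl-CBS-oxazaborolidine (20 mol %), catecholborane, toluene, −78 °C; then MeOH, K2CO3, rt
Reagents that add atoms: none
Why: Corey–Bakshi–Shibata reduction, in which the bulky α-bromoalkenyl group takes the large-group position and the slim alkynyl group the small one on the oxazaborolidine–borane complex, should set C1 as S, and methanolic K2CO3 then removes the C- and O-trimethylsilyl groups while the TBS ether stays.

Step 5
Reactants: 9 (2Z,4S)-3-bromo-2-[(TBS-oxy)methyl]hex-2-en-5-yne-1,4-diol; 10 allylmagnesium bromide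
Product: 12 (2Z,4S,5Z)-3-bromo-2-[(TBS-oxy)methyl]-5-(iodomethylidene)octa-2,7-diene-1,4-diol, via alkenylmagnesium bromide 11 (not isolated)
Conditions: 10 (5 equiv), Et2O, 0 °C to rt; then N-iodosuccinimide, THF, −78 to 0 °C
Reagents that add atoms: N-iodosuccinimide, O=C1CCC(=O)N1I
Why: Alkoxide-directed anti-carbomagnesiation of the terminal propargylic alkyne (allyl to C6, magnesium to C5 inside a five-membered chelate with the C1 alkoxide) followed by iodinolysis with retention should give the Z alkenyl iodide with iodine cis to C1, without touching the C1 stereocentre.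

Step 6
Reactants: 12 (2Z,4S,5Z)-3-bromo-2-[(TBS-oxy)methyl]-5-(iodomethylidene)octa-2,7-diene-1,4-diol
Product: 13 (5S)-4-bromo-3-[(TBS-oxy)methyl]-5-[(1Z)-1-iodopenta-1,4-dien-2-yl]furan-2(5H)-one
Conditions: TEMPO (20 mol %), PhI(OAc)2 (2.5 equiv), CH2Cl2, rt
Reagents that add atoms: none
Why: Oxoammonium (TEMPO) oxidation takes the primary allylic alcohol in preference to the hindered secondary one, and the aldehyde is trapped by the cis C1 hydroxyl as a lactol that is oxidised on to the butenolide (oxidative lactonisation), which fixes C4 at the carbonyl level and masks the C1 oxygen.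

Step 7
Reactants: 13 (5S)-4-bromo-3-[(TBS-oxy)methyl]-5-[(1Z)-1-iodopenta-1,4-dien-2-yl]furan-2(5H)-one
Product: 14 (5S)-4-bromo-3-[(TBS-oxy)methyl]-5-[(1Z)-1-iodopenta-1,4-dien-2-yl]-2,5-dihydrofuran-2-ol (both anomers)
Conditions: iBu2AlH (1.1 equiv), CH2Cl2, −78 °C; aqueous potassium sodium tartrate
Reagents that add atoms: none
Why: Partial reduction of a lactone with iBu2AlH at low temperature stops at the lactol because the tetrahedral aluminate survives until work-up; the new anomeric centre forms as a mixture that is of no consequence.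

Step 8
Reactants: 14 (5S)-4-bromo-3-[(TBS-oxy)methyl]-5-[(1Z)-1-iodopenta-1,4-dien-2-yl]-2,5-dihydrofuran-2-ol
Product: 15 (1R,4S)-3-bromo-2-[(TBS-oxy)methyl]-5-(prop-2-en-1-yl)cyclohexa-2,5-diene-1,4-diol (cis-diol)
Conditions: CrCl2 (8 equiv), NiCl2 (2 mol %), degassed DMSO/THF, rt, 0.005 M; work-up at pH 7
Reagents that add atoms: none
Why: Zerovalent nickel inserts into the C5–I bond, the alkenyl group passes to trivalent chromium with retention of the Z geometry, and the alkenylchromium adds to the C4 aldehyde that the lactol releases by ring–chain tautomerism, which forms the C4–C5 bond. The closest known reaction type is the intramolecular Nozaki–Hiyama–Kishi cyclisation of iodoalkenyl aldehydes, which also runs on lactols and tolerates free hydroxyls. The carbocycle C1–C6 closes in a 6-exo-trig mode at the aldehyde carbon, the two Z alkenes C2=C3 and C5=C6 holding both termini on the same side of C1. The new stereocentre C4 is controlled by C1: the C1 oxygen and the aldehyde oxygen should bind the same chromium atom in a five-membered O–Cr–C5=C6–C1 chelate, so both oxygens end on one face and the cis-1,4-diol results. The step needs selectivity for C–I over the C2–Br bond, secured by the much faster insertion of nickel into the iodide, and for the aldehyde over all other groups, which is inherent to alkenylchromium reagents. The product is a bis-allylic diol that would lose water to an arene under acid, so the work-up is kept neutral.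

Step 9
Reactants: 15 (1R,4S)-3-bromo-2-[(TBS-oxy)methyl]-5-(prop-2-en-1-yl)cyclohexa-2,5-diene-1,4-diol
Product: 16 (1R,2S,5S,6S)-3-bromo-4-[(TBS-oxy)methyl]-1-(prop-2-en-1-yl)-7-oxabicyclo[4.1.0]hept-3-ene-2,5-diol
Conditions: VO(acac)2 (5 mol %), t-BuOOH (1.5 equiv), CH2Cl2, 0 °C
Reagents that add atoms: tert-butyl hydroperoxide, CC(C)(C)OO
Why: Hydroxyl-directed vanadium-catalysed epoxidation: both cis hydroxyls are allylic to C5=C6 and deliver the oxygen to their own face, so C5 and C6 are set syn to the C4 hydroxyl, while the bromine-bearing tetrasubstituted C2=C3 bond is too electron-poor and the allyl group too remote to compete.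

Step 10
Reactants: 16 (1R,2S,5S,6S)-3-bromo-4-[(TBS-oxy)methyl]-1-(prop-2-en-1-yl)-7-oxabicyclo[4.1.0]hept-3-ene-2,5-diol
Product: 17 (1R,2S,5S,6S)-3-bromo-5-(TBS-oxy)-4-[(TBS-oxy)methyl]-1-(prop-2-en-1-yl)-7-oxabicyclo[4.1.0]hept-3-en-2-ol
Conditions: TBSCl (1.1 equiv), imidazole, DMF, 0 °C
Reagents that add atoms: tert-butyl(chloro)dimethylsilane, CC(C)(C)[Si](C)(C)Cl
Why: Silyl ether formation with a bulky chlorosilane should take the C4 hydroxyl, which has the epoxide CH as a neighbour, ahead of the C1 hydroxyl, which is wedged between the quaternary epoxide carbon and the bromine-bearing alkene carbon.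

Step 11
Reactants: 17 (1R,2S,5S,6S)-3-bromo-5-(TBS-oxy)-4-[(TBS-oxy)methyl]-1-(prop-2-en-1-yl)-7-oxabicyclo[4.1.0]hept-3-en-2-ol
Product: 18 (1S,5S,6S)-3-bromo-5-(TBS-oxy)-4-[(TBS-oxy)methyl]-1-(prop-2-en-1-yl)-7-oxabicyclo[4.1.0]hept-3-en-2-one
Conditions: Dess–Martin periodinane, NaHCO3, CH2Cl2, 0 °C to rt
Reagents that add atoms: none
Why: Dess–Martin oxidation of the remaining secondary allylic alcohol gives the α-bromo enone under buffered neutral conditions, and with C5–C6 now an epoxide the ketone can no longer tautomerise to a phenol.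

Step 12
Reactants: 18 (1S,5S,6S)-3-bromo-5-(TBS-oxy)-4-[(TBS-oxy)methyl]-1-(prop-2-en-1-yl)-7-oxabicyclo[4.1.0]hept-3-en-2-one; 19 methacrolein
Product: 20 (2E)-4-[(1S,5S,6S)-3-bromo-5-(TBS-oxy)-4-[(TBS-oxy)methyl]-2-oxo-7-oxabicyclo[4.1.0]hept-3-en-1-yl]-2-methylbut-2-enal
Conditions: second-generation Hoveyda–Grubbs catalyst (5 mol %), 19 (10 equiv), CH2Cl2, 40 °C
Reagents that add atoms: none
Why: Olefin cross-metathesis of the terminal allyl group with the 1,1-disubstituted enal should give the E trisubstituted enal under thermodynamic control, the tetrasubstituted bromo-enone alkene being inert to the ruthenium carbene.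

Step 13
Reactants: 21 hept-1-yne
Product: 22 tributyl[(1E)-hept-1-en-1-yl]stannane
Conditions: Bu3SnH, AIBN (cat.), neat, 90 °C
Reagents that add atoms: tributyltin hydride, CCCC[SnH](CCCC)CCCC
Why: Radical hydrostannation of a terminal alkyne places tin on the terminal carbon and equilibrates under the conditions to the E alkenylstannane.

Step 14
Reactants: 20 (2E)-4-[(1S,5S,6S)-3-bromo-5-(TBS-oxy)-4-[(TBS-oxy)methyl]-2-oxo-7-oxabicyclo[4.1.0]hept-3-en-1-yl]-2-methylbut-2-enal; 22 tributyl[(1E)-hept-1-en-1-yl]stannane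
Product: 23 (2E)-4-[(1S,5S,6S)-5-(TBS-oxy)-4-[(TBS-oxy)methyl]-3-[(1E)-hept-1-en-1-yl]-2-oxo-7-oxabicyclo[4.1.0]hept-3-en-1-yl]-2-methylbut-2-enal
Conditions: Pd2(dba)3 (5 mol %), AsPh3 (20 mol %), toluene, 90 °C
Reagents that add atoms: none
Why: Stille cross-coupling at the α-bromo enone carbon proceeds with retention of the E geometry of the stannane under neutral conditions that spare the base-sensitive epoxy enone and the enal.

Step 15
Reactants: 23 (2E)-4-[(1S,5S,6S)-5-(TBS-oxy)-4-[(TBS-oxy)methyl]-3-[(1E)-hept-1-en-1-yl]-2-oxo-7-oxabicyclo[4.1.0]hept-3-en-1-yl]-2-methylbut-2-enal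
Product: 24 (2E)-4-[(1S,5S,6S)-5-(TBS-oxy)-4-[(TBS-oxy)methyl]-3-[(1E)-hept-1-en-1-yl]-2-oxo-7-oxabicyclo[4.1.0]hept-3-en-1-yl]-2-methylbut-2-enoic acid
Conditions: NaClO2, NaH2PO4, 2-methylbut-2-ene, t-BuOH/H2O, 0 °C to rt
Reagents that add atoms: sodium chlorite, [Na+].[O-]Cl=O
Why: Pinnick oxidation converts the enal into the acid without moving the alkene, the alkene scavenger removing hypochlorous acid before it can attack the diene.

Step 16
Reactants: 24 (2E)-4-[(1S,5S,6S)-5-(TBS-oxy)-4-[(TBS-oxy)methyl]-3-[(1E)-hept-1-en-1-yl]-2-oxo-7-oxabicyclo[4.1.0]hept-3-en-1-yl]-2-methylbut-2-enoic acid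
Product: 25 (2E)-4-[(1S,5S,6S)-3-[(1E)-hept-1-en-1-yl]-5-hydroxy-4-(hydroxymethyl)-2-oxo-7-oxabicyclo[4.1.0]hept-3-en-1-yl]-2-methylbut-2-enoic acid (target)
Conditions: HF·pyridine, pyridine/THF, 0 °C to rt
Reagents that add atoms: none
Why: Fluoride-mediated cleavage of both silyl ethers under buffered conditions that the epoxy enone tolerates releases the C4 hydroxyl and the hydroxymethyl group without affecting any stereocentre.

Compound list
1 | 3,4-dibromofuran-2(5H)-one | O=C1OCC(Br)=C1Br | starting material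
2 | (tributylstannyl)methanol | CCCC[Sn](CCCC)(CCCC)CO | starting material
3 | 3-bromo-4-(hydroxymethyl)furan-2(5H)-one | O=C1OCC(CO)=C1Br | intermediate
4 | 3-bromo-4-[(TBS-oxy)methyl]furan-2(5H)-one | CC(C)(C)[Si](C)(C)OCC1=C(Br)C(=O)OC1 | intermediate
5 | ethynyltrimethylsilane | C#C[Si](C)(C)C | starting material
6 | dichlorocerium alkoxide of (4Z)-4-bromo-5-[(TBS-oxy)methyl]-6-hydroxy-1-(trimethylsilyl)hex-4-en-1-yn-3-one (ring-opened adduct, C4 oxygen cis to the ketone) | O=C(C#C[Si](C)(C)C)/C(Br)=C(CO[Si](C)(C)C(C)(C)C)\CO[Ce](Cl)Cl | intermediate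
7 | (4Z)-4-bromo-5-[(TBS-oxy)methyl]-1-(trimethylsilyl)-6-(TMS-oxy)hex-4-en-1-yn-3-one | O=C(C#C[Si](C)(C)C)/C(Br)=C(CO[Si](C)(C)C(C)(C)C)\CO[Si](C)(C)C | intermediate
8 | (3S,4Z)-4-bromo-5-[(TBS-oxy)methyl]-1-(trimethylsilyl)-6-(TMS-oxy)hex-4-en-1-yn-3-ol | O[C@@H](C#C[Si](C)(C)C)/C(Br)=C(CO[Si](C)(C)C(C)(C)C)\CO[Si](C)(C)C | intermediate
9 | (2Z,4S)-3-bromo-2-[(TBS-oxy)methyl]hex-2-en-5-yne-1,4-diol | O[C@@H](C#C)/C(Br)=C(CO[Si](C)(C)C(C)(C)C)\CO | intermediate
10 | allylmagnesium bromide | C=CC[Mg]Br | starting material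
11 | tris(bromomagnesium) species from 9: both hydroxyls as bromomagnesium alkoxides, allyl on C6, bromomagnesium on C5 cis to C1 | Br[Mg]O[C@@H](/C(CC=C)=C\[Mg]Br)/C(Br)=C(CO[Si](C)(C)C(C)(C)C)\CO[Mg]Br | intermediate
12 | (2Z,4S,5Z)-3-bromo-2-[(TBS-oxy)methyl]-5-(iodomethylidene)octa-2,7-diene-1,4-diol | O[C@@H](/C(CC=C)=C\I)/C(Br)=C(CO[Si](C)(C)C(C)(C)C)\CO | intermediate
13 | (5S)-4-bromo-3-[(TBS-oxy)methyl]-5-[(1Z)-1-iodopenta-1,4-dien-2-yl]furan-2(5H)-one | O=C1O[C@@H](/C(CC=C)=C\I)C(Br)=C1CO[Si](C)(C)C(C)(C)C | intermediate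
14 | (5S)-4-bromo-3-[(TBS-oxy)methyl]-5-[(1Z)-1-iodopenta-1,4-dien-2-yl]-2,5-dihydrofuran-2-ol, both anomers | OC1O[C@@H](/C(CC=C)=C\I)C(Br)=C1CO[Si](C)(C)C(C)(C)C | intermediate
15 | (1R,4S)-3-bromo-2-[(TBS-oxy)methyl]-5-(prop-2-en-1-yl)cyclohexa-2,5-diene-1,4-diol (hydroxyls cis) | BrC1=C(CO[Si](C)(C)C(C)(C)C)[C@H](O)C=C(CC=C)[C@@H]1O | intermediate
16 | (1R,2S,5S,6S)-3-bromo-4-[(TBS-oxy)methyl]-1-(prop-2-en-1-yl)-7-oxabicyclo[4.1.0]hept-3-ene-2,5-diol (epoxide syn to both hydroxyls) | BrC1=C(CO[Si](C)(C)C(C)(C)C)[C@H](O)[C@@H]2O[C@]2(CC=C)[C@@H]1O | intermediate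
17 | (1R,2S,5S,6S)-3-bromo-5-(TBS-oxy)-4-[(TBS-oxy)methyl]-1-(prop-2-en-1-yl)-7-oxabicyclo[4.1.0]hept-3-en-2-ol | BrC1=C(CO[Si](C)(C)C(C)(C)C)[C@H](O[Si](C)(C)C(C)(C)C)[C@@H]2O[C@]2(CC=C)[C@@H]1O | intermediate
18 | (1S,5S,6S)-3-bromo-5-(TBS-oxy)-4-[(TBS-oxy)methyl]-1-(prop-2-en-1-yl)-7-oxabicyclo[4.1.0]hept-3-en-2-one | BrC1=C(CO[Si](C)(C)C(C)(C)C)[C@H](O[Si](C)(C)C(C)(C)C)[C@@H]2O[C@]2(CC=C)C1=O | intermediate
19 | methacrolein (2-methylprop-2-enal) | CC(=C)C=O | starting material
20 | (2E)-4-[(1S,5S,6S)-3-bromo-5-(TBS-oxy)-4-[(TBS-oxy)methyl]-2-oxo-7-oxabicyclo[4.1.0]hept-3-en-1-yl]-2-methylbut-2-enal | BrC1=C(CO[Si](C)(C)C(C)(C)C)[C@H](O[Si](C)(C)C(C)(C)C)[C@@H]2O[C@]2(C/C=C(\C)C=O)C1=O | intermediate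
21 | hept-1-yne | CCCCCC#C | starting material
22 | tributyl[(1E)-hept-1-en-1-yl]stannane | CCCCC/C=C/[Sn](CCCC)(CCCC)CCCC | intermediate
23 | (2E)-4-[(1S,5S,6S)-5-(TBS-oxy)-4-[(TBS-oxy)methyl]-3-[(1E)-hept-1-en-1-yl]-2-oxo-7-oxabicyclo[4.1.0]hept-3-en-1-yl]-2-methylbut-2-enal | CCCCC/C=C/C1=C(CO[Si](C)(C)C(C)(C)C)[C@H](O[Si](C)(C)C(C)(C)C)[C@@H]2O[C@]2(C/C=C(\C)C=O)C1=O | intermediate
24 | (2E)-4-[(1S,5S,6S)-5-(TBS-oxy)-4-[(TBS-oxy)methyl]-3-[(1E)-hept-1-en-1-yl]-2-oxo-7-oxabicyclo[4.1.0]hept-3-en-1-yl]-2-methylbut-2-enoic acid | CCCCC/C=C/C1=C(CO[Si](C)(C)C(C)(C)C)[C@H](O[Si](C)(C)C(C)(C)C)[C@@H]2O[C@]2(C/C=C(\C)C(=O)O)C1=O | intermediate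
25 | (2E)-4-[(1S,5S,6S)-3-[(1E)-hept-1-en-1-yl]-5-hydroxy-4-(hydroxymethyl)-2-oxo-7-oxabicyclo[4.1.0]hept-3-en-1-yl]-2-methylbut-2-enoic acid | CCCCC/C=C/C1=C(CO)[C@H](O)[C@@H]2O[C@]2(C/C=C(\C)C(=O)O)C1=O | target

Total step count: 16. Longest linear sequence: 15 steps (steps 1 to 12 and 14 to 16; step 13 makes the stannane on a side branch).

Steps most likely to fail

Step 8. The lactol may open too slowly, so that dehydration to the furan or simple reduction of the alkenyl iodide wins. The chromium chelate may also fail to enforce the cis facial selectivity at C4; the trans diol would then have to be separated. Fallback: setting out from 12, both hydroxyls are silylated with Et3SiOTf and 2,6-lutidine to the bis(triethylsilyl) ether F1. Swern oxidation converts the primary triethylsilyl ether directly into the aldehyde F2, with the C1 oxygen still silylated. The ring is then closed under reagent control (CrCl2, NiCl2, a chiral oxazoline–sulfonamide ligand, Et3N) to the C1-silylated cis-dienediol F3. Epoxidation directed by the free C4 hydroxyl (VO(acac)2, t-BuOOH) gives the epoxy alcohol F4, TBSOTf gives the fully silylated epoxide F5, and selective methanolysis of the triethylsilyl ether (PPTS, MeOH) comes back to the route at 17.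

Step 3. The acetylide may remove a γ-proton of the butenolide instead of adding to the carbonyl, or the adduct may be silylated in its closed form and later lose water to a furan. Fallback: setting out from 4, the lactone is opened with Me3Al and MeNH(OMe)·HCl and the released hydroxyl is silylated in the same flask (Me3SiCl, imidazole) to the Weinreb amide F6. Lithium (trimethylsilyl)acetylide then adds once to the amide and comes back to the route at 7.

Step 10. The two secondary hydroxyls may be silylated at similar rates, which would give mixtures of mono- and bis-silyl ethers. Fallback: setting out from 15, the silylation is moved to the planar dienediol, where the C4 hydroxyl has a CH neighbour and the C1 hydroxyl is flanked by two substituted alkene carbons. TBSCl and imidazole at −20 °C should then give the mono-silyl ether F7, and the remaining C1 hydroxyl alone directs the vanadium epoxidation (VO(acac)2, t-BuOOH), which comes back to the route at 17.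

Further compounds
F1 | step 8 | 1,4-bis(triethylsilyl) ether of 12: (2Z,4S,5Z)-3-bromo-2-[(TBS-oxy)methyl]-5-(iodomethylidene)-1,4-bis(TES-oxy)octa-2,7-diene | CC[Si](CC)(CC)O[C@@H](/C(CC=C)=C\I)/C(Br)=C(CO[Si](C)(C)C(C)(C)C)\CO[Si](CC)(CC)CC
F2 | step 8 | (2E,4S,5Z)-3-bromo-2-[(TBS-oxy)methyl]-5-(iodomethylidene)-4-(TES-oxy)octa-2,7-dienal (aldehyde cis to C1) | CC[Si](CC)(CC)O[C@@H](/C(CC=C)=C\I)/C(Br)=C(CO[Si](C)(C)C(C)(C)C)\C=O
F3 | step 8 | (1R,4S)-3-bromo-2-[(TBS-oxy)methyl]-5-(prop-2-en-1-yl)-4-(TES-oxy)cyclohexa-2,5-dien-1-ol (oxygens cis) | BrC1=C(CO[Si](C)(C)C(C)(C)C)[C@H](O)C=C(CC=C)[C@@H]1O[Si](CC)(CC)CC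
F4 | step 8 | triethylsilyl ether of 16 at the C1 hydroxyl (the one next to the quaternary epoxide carbon), C4 hydroxyl free | BrC1=C(CO[Si](C)(C)C(C)(C)C)[C@H](O)[C@@H]2O[C@]2(CC=C)[C@@H]1O[Si](CC)(CC)CC
F5 | step 8 | triethylsilyl ether of 17 at the C1 hydroxyl | BrC1=C(CO[Si](C)(C)C(C)(C)C)[C@H](O[Si](C)(C)C(C)(C)C)[C@@H]2O[C@]2(CC=C)[C@@H]1O[Si](CC)(CC)CC
F6 | step 3 | (2Z)-2-bromo-3-[(TBS-oxy)methyl]-N-methoxy-N-methyl-4-(TMS-oxy)but-2-enamide | CON(C)C(=O)/C(Br)=C(CO[Si](C)(C)C(C)(C)C)\CO[Si](C)(C)C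
F7 | step 10 | (1S,4R)-2-bromo-4-(TBS-oxy)-3-[(TBS-oxy)methyl]-6-(prop-2-en-1-yl)cyclohexa-2,5-dien-1-ol (oxygens cis) | BrC1=C(CO[Si](C)(C)C(C)(C)C)[C@H](O[Si](C)(C)C(C)(C)C)C=C(CC=C)[C@@H]1O
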